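**Plan**

1. Cuts: first the O–C(CH3)2 bond of the ring B chromene (oxa-6π closure of an ortho-quinone methide, reached from the catechol of diprenyl tetrol 22); then the C6–CH2 bond of ring A (Claisen shift from O5, allyl-to-prenyl metathesis), C3–C1' (Suzuki–Miyaura), C1'–B and C5'–prenyl of ring B (C–H borylation, ortho-lithiation), and the pyranone O1–C2–C3 unit (enaminone iodocyclization).
2. Forward: acetophenone 1 gives 3-iodochromone 9 (pyranone closed); catechol 10 gives prenyl boronate 16; coupling gives the isoflavone; ring A is prenylated; the MOM groups come off; the pyran ring of the chromene is closed last.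
3. Enabling feature: ring B has the O3'/O4' catechol with the prenyl group on C5', ortho to O4'. Only this ring can reach the quinone oxidation level; tautomerization of C1''H2 then gives the oxatriene O4'=C4'–C5'=C1''–C2''=C3'', which closes O4'–C3''. This oxidation level is the only helper and is spent in the closure.
4. Stereochemistry: the target has no stereocentre; the chromene ring alkene is cis by necessity.

Key step: step 11

Remark: isoflavone numbering is used (ring A C5 to C8, ring B C1' to C6'; C1'' to C3'' are the carbons of the ring B prenyl group counted from the ring). All numbered starting materials are taken as commercial.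

**Route**

Step 1
Reactants: 1 2,4,6-trihydroxyacetophenone; 2 chloromethyl methyl ether (MOMCl)
Product: 3 1-[2,6-dihydroxy-4-(methoxymethoxy)phenyl]ethan-1-one
Conditions: MOMCl (1.05 equiv), K2CO3, acetone, 0 °C to rt
Reagents that add atoms: chloromethyl methyl ether, COCCl
Why: Williamson-type O-alkylation in which the 4-OH, para to the acetyl group and not held in the hydrogen-bonded chelate with the carbonyl, should be etherified first by one equivalent of reagent.

Step 2
Reactants: 3 1-[2,6-dihydroxy-4-(methoxymethoxy)phenyl]ethan-1-one; 4 allyl bromide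
Product: 5 1-[2-(allyloxy)-6-hydroxy-4-(methoxymethoxy)phenyl]ethan-1-one
Conditions: allyl bromide (1.1 equiv), K2CO3, acetone, reflux
Reagents that add atoms: allyl bromide, C=CCBr
Why: Williamson ether synthesis on one of the two equivalent ortho hydroxyls; the remaining hydroxyl is then locked in the carbonyl chelate and should resist a second alkylation.

Step 3
Reactants: 5 1-[2-(allyloxy)-6-hydroxy-4-(methoxymethoxy)phenyl]ethan-1-one; 6 N,N-dimethylformamide dimethyl acetal (DMF-DMA); 7 iodine
Product: 9 5-(allyloxy)-3-iodo-7-(methoxymethoxy)-4H-chromen-4-one, via enaminone 8 (not isolated)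
Conditions: DMF-DMA, 95 °C; evaporate; then I2, pyridine, CHCl3, rt
Reagents that add atoms: N,N-dimethylformamide dimethyl acetal, COC(OC)N(C)C; iodine, II
Why: Condensation of the methyl ketone with DMF-DMA gives the enaminone, and iodine then brings about iodocyclization of the 2-hydroxyaryl enaminone to the 3-iodochromone with loss of dimethylamine; since only one phenol is free, the allyloxy oxygen is fixed as O5.

Step 4
Reactants: 10 catechol; 2 chloromethyl methyl ether (MOMCl)
Product: 11 1,2-bis(methoxymethoxy)benzene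
Conditions: NaH, MOMCl, DMF, 0 °C to rt
Reagents that add atoms: chloromethyl methyl ether, COCCl
Why: Double Williamson etherification of the catechol dianion, which installs the two MOM ethers that direct the next metalation.

Step 5
Reactants: 11 1,2-bis(methoxymethoxy)benzene; 12 1-bromo-3-methylbut-2-ene (prenyl bromide)
Product: 14 1,2-bis(methoxymethoxy)-3-(3-methylbut-2-en-1-yl)benzene, via aryllithium 13 (not isolated)
Conditions: n-BuLi, THF, 0 °C; then CuBr·SMe2 (10 mol %), prenyl bromide, −78 °C to rt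
Reagents that add atoms: 1-bromo-3-methylbut-2-ene, CC(C)=CCBr
Why: Directed ortho-metalation by the MOM ether places lithium on C3, and copper-catalysed SN2 allylic substitution on prenyl bromide should give the linear prenyl arene.

Step 6
Reactants: 14 1,2-bis(methoxymethoxy)-3-(3-methylbut-2-en-1-yl)benzene; 15 bis(pinacolato)diboron (B2pin2)
Product: 16 2-[3,4-bis(methoxymethoxy)-5-(3-methylbut-2-en-1-yl)phenyl]-4,4,5,5-tetramethyl-1,3,2-dioxaborolane
Conditions: [Ir(OMe)(cod)]2 (1.5 mol %), 4,4'-di-tert-butyl-2,2'-bipyridine (3 mol %), B2pin2 (1.0 equiv), THF, 60 °C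
Reagents that add atoms: bis(pinacolato)diboron, CC1(C)OB(OC1(C)C)B1OC(C)(C)C(C)(C)O1
Why: Iridium-catalysed aromatic C–H borylation is steered by sterics, so in this 1,2,3-trisubstituted arene only C5, the one C–H without an ortho substituent, should react, while the trisubstituted alkene is a poor partner for hydroboration.

Step 7
Reactants: 9 5-(allyloxy)-3-iodo-7-(methoxymethoxy)-4H-chromen-4-one; 16 2-[3,4-bis(methoxymethoxy)-5-(3-methylbut-2-en-1-yl)phenyl]-4,4,5,5-tetramethyl-1,3,2-dioxaborolane
Product: 17 5-(allyloxy)-3-[3,4-bis(methoxymethoxy)-5-(3-methylbut-2-en-1-yl)phenyl]-7-(methoxymethoxy)-4H-chromen-4-one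
Conditions: Pd(dppf)Cl2 (5 mol %), K2CO3, 1,4-dioxane/H2O, 80 °C
Reagents that add atoms: none
Why: Suzuki–Miyaura coupling of a 3-iodochromone with an arylboronate is the standard isoflavone assembly, and oxidative addition of zerovalent palladium into the C3–I bond should be much faster than ionization of the allyl aryl ether.

Step 8
Reactants: 17 5-(allyloxy)-3-[3,4-bis(methoxymethoxy)-5-(3-methylbut-2-en-1-yl)phenyl]-7-(methoxymethoxy)-4H-chromen-4-one
Product: 19 6-allyl-3-[3,4-bis(methoxymethoxy)-5-(3-methylbut-2-en-1-yl)phenyl]-5-hydroxy-7-(methoxymethoxy)-4H-chromen-4-one, via cyclohexadienone 18 (not isolated)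
Conditions: N,N-diethylaniline, 200 °C, sealed tube
Reagents that add atoms: none
Why: Aromatic Claisen rearrangement in which the [3,3] shift from O5 can reach only C6, because the other ortho position is the ring-fusion carbon C4a; the amine solvent should speed tautomerization of dienone 18 (its C6 stereocentre is transient) to the chelated 5-phenol.

Step 9
Reactants: 19 6-allyl-3-[3,4-bis(methoxymethoxy)-5-(3-methylbut-2-en-1-yl)phenyl]-5-hydroxy-7-(methoxymethoxy)-4H-chromen-4-one; 20 2-methylbut-2-ene
Product: 21 3-[3,4-bis(methoxymethoxy)-5-(3-methylbut-2-en-1-yl)phenyl]-5-hydroxy-7-(methoxymethoxy)-6-(3-methylbut-2-en-1-yl)-4H-chromen-4-one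
Conditions: second-generation Grubbs catalyst (5 mol %), 2-methylbut-2-ene (excess), CH2Cl2, 40 °C, sealed tube
Reagents that add atoms: 2-methylbut-2-ene, CC=C(C)C
Why: Olefin cross-metathesis of the terminal allyl group with excess 2-methylbut-2-ene turns allyl into prenyl with loss of propene, while the ring B prenyl group, a trisubstituted alkene, can undergo only degenerate exchange.

Step 10
Reactants: 21 3-[3,4-bis(methoxymethoxy)-5-(3-methylbut-2-en-1-yl)phenyl]-5-hydroxy-7-(methoxymethoxy)-6-(3-methylbut-2-en-1-yl)-4H-chromen-4-one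
Product: 22 3-[3,4-dihydroxy-5-(3-methylbut-2-en-1-yl)phenyl]-5,7-dihydroxy-6-(3-methylbut-2-en-1-yl)-4H-chromen-4-one
Conditions: 3 M HCl (aq), MeOH, 45 °C
Reagents that add atoms: none
Why: Acid-catalysed acetal exchange removes the three MOM groups, and mild conditions should keep the two prenyl groups from acid-mediated chroman formation.

Step 11
Reactants: 22 3-[3,4-dihydroxy-5-(3-methylbut-2-en-1-yl)phenyl]-5,7-dihydroxy-6-(3-methylbut-2-en-1-yl)-4H-chromen-4-one
Product: 25 Gancaonin H, via ortho-quinone 23 (not isolated), via ortho-quinone methide 24 (not isolated)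
Conditions: DDQ (1.0 equiv, added slowly), 1,4-dioxane, rt, then 60 °C
Reagents that add atoms: none
Why: DDQ should oxidize the ring B catechol (O3'/O4'), the most easily oxidized site, to ortho-quinone 23, whose C1'' methylene (allylic and vinylogously alpha to the C3' carbonyl) tautomerizes to the 3'-hydroxy ortho-quinone methide 24 (the same species would also arise from direct benzylic hydride abstraction); this 1-oxatriene O4'=C4'–C5'=C1''–C2''=C3'' then closes the O4'–C3'' bond and ring B becomes aromatic again. The closest known reaction type is the DDQ dehydrogenative cyclization of ortho-prenylphenols to 2,2-dimethyl-2H-chromenes, with the base- or acid-promoted isomerization of prenylquinones to chromenols as the model for the tautomerization. The pyran ring is closed by a thermal disrotatory six-electron (oxa-6π) electrocyclization of the (Z)-dienone, the bond forming between the carbonyl oxygen and the dimethyl-substituted terminus. No stereocentre is created, because the new sp3 carbon carries two methyl groups and the ring alkene can only be cis. Two selectivities are needed: ring B must react and ring A must not, which should hold because the meta-related, acyl-deactivated 5,7-dihydroxy system of ring A cannot reach a quinone and its prenyl group is dehydrogenated by DDQ only under more forcing conditions than one equivalent at room temperature; and the ether must form at O4' and not at O3', which is secured because only O4' is ortho to C5' and so only it belongs to the oxatriene.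

**Compound list**

1 | 2,4,6-trihydroxyacetophenone | CC(=O)c1c(O)cc(O)cc1O | starting material
2 | chloromethyl methyl ether | COCCl | starting material
3 | 1-[2,6-dihydroxy-4-(methoxymethoxy)phenyl]ethan-1-one | CC(=O)c1c(O)cc(OCOC)cc1O | intermediate
4 | allyl bromide | C=CCBr | starting material
5 | 1-[2-(allyloxy)-6-hydroxy-4-(methoxymethoxy)phenyl]ethan-1-one | CC(=O)c1c(O)cc(OCOC)cc1OCC=C | intermediate
6 | N,N-dimethylformamide dimethyl acetal | COC(OC)N(C)C | starting material
7 | iodine | II | starting material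
8 | (E)-1-[2-(allyloxy)-6-hydroxy-4-(methoxymethoxy)phenyl]-3-(dimethylamino)prop-2-en-1-one; not isolated | CN(C)/C=C/C(=O)c1c(O)cc(OCOC)cc1OCC=C | intermediate
9 | 5-(allyloxy)-3-iodo-7-(methoxymethoxy)-4H-chromen-4-one | O=c1c(I)coc2cc(OCOC)cc(OCC=C)c12 | intermediate
10 | catechol | Oc1ccccc1O | starting material
11 | 1,2-bis(methoxymethoxy)benzene | COCOc1ccccc1OCOC | intermediate
12 | 1-bromo-3-methylbut-2-ene | CC(C)=CCBr | starting material
13 | [2,3-bis(methoxymethoxy)phenyl]lithium; not isolated | [Li]c1cccc(OCOC)c1OCOC | intermediate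
14 | 1,2-bis(methoxymethoxy)-3-(3-methylbut-2-en-1-yl)benzene | CC(C)=CCc1cccc(OCOC)c1OCOC | intermediate
15 | bis(pinacolato)diboron | CC1(C)OB(OC1(C)C)B1OC(C)(C)C(C)(C)O1 | starting material
16 | 2-[3,4-bis(methoxymethoxy)-5-(3-methylbut-2-en-1-yl)phenyl]-4,4,5,5-tetramethyl-1,3,2-dioxaborolane | CC(C)=CCc1cc(B2OC(C)(C)C(C)(C)O2)cc(OCOC)c1OCOC | intermediate
17 | 5-(allyloxy)-3-[3,4-bis(methoxymethoxy)-5-(3-methylbut-2-en-1-yl)phenyl]-7-(methoxymethoxy)-4H-chromen-4-one | O=c1c(-c2cc(CC=C(C)C)c(OCOC)c(OCOC)c2)coc2cc(OCOC)cc(OCC=C)c12 | intermediate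
18 | 6-allyl-3-[3,4-bis(methoxymethoxy)-5-(3-methylbut-2-en-1-yl)phenyl]-7-(methoxymethoxy)-6H-chromene-4,5-dione, racemic at C6; not isolated | O=C1C(CC=C)C(OCOC)=CC2=C1C(=O)C(-c1cc(CC=C(C)C)c(OCOC)c(OCOC)c1)=CO2 | intermediate
19 | 6-allyl-3-[3,4-bis(methoxymethoxy)-5-(3-methylbut-2-en-1-yl)phenyl]-5-hydroxy-7-(methoxymethoxy)-4H-chromen-4-one | O=c1c(-c2cc(CC=C(C)C)c(OCOC)c(OCOC)c2)coc2cc(OCOC)c(CC=C)c(O)c12 | intermediate
20 | 2-methylbut-2-ene | CC=C(C)C | starting material
21 | 3-[3,4-bis(methoxymethoxy)-5-(3-methylbut-2-en-1-yl)phenyl]-5-hydroxy-7-(methoxymethoxy)-6-(3-methylbut-2-en-1-yl)-4H-chromen-4-one | O=c1c(-c2cc(CC=C(C)C)c(OCOC)c(OCOC)c2)coc2cc(OCOC)c(CC=C(C)C)c(O)c12 | intermediate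
22 | 3-[3,4-dihydroxy-5-(3-methylbut-2-en-1-yl)phenyl]-5,7-dihydroxy-6-(3-methylbut-2-en-1-yl)-4H-chromen-4-one | O=c1c(-c2cc(CC=C(C)C)c(O)c(O)c2)coc2cc(O)c(CC=C(C)C)c(O)c12 | intermediate
23 | 5-[5,7-dihydroxy-6-(3-methylbut-2-en-1-yl)-4-oxo-4H-chromen-3-yl]-3-(3-methylbut-2-en-1-yl)cyclohexa-3,5-diene-1,2-dione; not isolated | O=C1C(=O)C(CC=C(C)C)=CC(c2coc3cc(O)c(CC=C(C)C)c(O)c3c2=O)=C1 | intermediate
24 | 3-[(3Z)-5-hydroxy-3-(3-methylbut-2-en-1-ylidene)-4-oxocyclohexa-1,5-dien-1-yl]-5,7-dihydroxy-6-(3-methylbut-2-en-1-yl)-4H-chromen-4-one; not isolated | O=C1C(O)=CC(c2coc3cc(O)c(CC=C(C)C)c(O)c3c2=O)=C/C1=C/C=C(C)C | intermediate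
25 | Gancaonin H, 5,7-dihydroxy-3-(8-hydroxy-2,2-dimethyl-2H-chromen-6-yl)-6-(3-methylbut-2-en-1-yl)-4H-chromen-4-one | CC(C)=CCc1c(O)cc2occ(-c3cc(O)c4c(c3)C=CC(C)(C)O4)c(=O)c2c1O | target

**Count and risks**

Total step count: 11. Longest linear sequence: 8 steps (steps 1 to 3 and 7 to 11, or steps 4 to 6 and 7 to 11).

Steps most likely to fail:

1. Step 11. The oxidation may run past the ring B event or lose site selectivity (dehydrogenation at the ring A prenyl group), or the electrophilic ortho-quinone may be captured intermolecularly before it tautomerizes. The fallback builds the chromene early and without an oxidant, by the thermal aryl propargyl ether cascade; it sets out from 10 and 9 and comes back at 25. Catechol 10 is mono-protected (MOMCl, one equivalent, K2CO3, acetone) to 2-(methoxymethoxy)phenol F1. Bromination para to the free hydroxyl (NBS, MeCN, 0 °C) gives 4-bromo-2-(methoxymethoxy)phenol F2. Etherification with 3-chloro-3-methylbut-1-yne (DBU, CuCl2 cat., MeCN, 0 °C) gives 4-bromo-2-(methoxymethoxy)-1-[(2-methylbut-3-yn-2-yl)oxy]benzene F3. Heating in N,N-diethylaniline at 160 °C brings about propargyl Claisen shift to the only free ortho carbon, 1,5-hydrogen shift and oxa-6π closure, which gives 6-bromo-8-(methoxymethoxy)-2,2-dimethyl-2H-chromene F4. Miyaura borylation (Pd(dppf)Cl2, B2pin2, KOAc, 1,4-dioxane, 80 °C) gives 2-[8-(methoxymethoxy)-2,2-dimethyl-2H-chromen-6-yl]-4,4,5,5-tetramethyl-1,3,2-dioxaborolane F5. Suzuki–Miyaura coupling with 9 as in step 7 gives 5-(allyloxy)-7-(methoxymethoxy)-3-[8-(methoxymethoxy)-2,2-dimethyl-2H-chromen-6-yl]-4H-chromen-4-one F6. Claisen rearrangement as in step 8 gives 6-allyl-5-hydroxy-7-(methoxymethoxy)-3-[8-(methoxymethoxy)-2,2-dimethyl-2H-chromen-6-yl]-4H-chromen-4-one F7. Cross-metathesis as in step 9 gives 5-hydroxy-7-(methoxymethoxy)-3-[8-(methoxymethoxy)-2,2-dimethyl-2H-chromen-6-yl]-6-(3-methylbut-2-en-1-yl)-4H-chromen-4-one F8. Acid cleavage of the two MOM groups as in step 10 then gives 25.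

2. Step 6. The iridium hydride and boryl species may hydroborate or isomerize the prenyl double bond, or the borylation may not be fully site-selective. The fallback brings in the coupling handle as bromine before any C–H functionalization; it sets out from 10 and comes back at 16. Catechol 10 is taken through 2-(methoxymethoxy)phenol F1 to 4-bromo-2-(methoxymethoxy)phenol F2 as described above. Ortho C-prenylation of the sodium phenoxide (NaH, toluene, prenyl bromide 12), for which only C6 is open, gives 4-bromo-2-(methoxymethoxy)-6-(3-methylbut-2-en-1-yl)phenol F9. Protection (MOMCl, NaH, DMF) gives 5-bromo-1,2-bis(methoxymethoxy)-3-(3-methylbut-2-en-1-yl)benzene F10. Miyaura borylation (Pd(dppf)Cl2, B2pin2 15, KOAc, 1,4-dioxane, 80 °C) gives 16.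

3. Step 8. The allyl group may migrate on by a second [3,3] shift from C6 to C8 before dienone 18 tautomerizes, or the substrate may degrade at 200 °C. The fallback replaces the thermal sigmatropic shift by an ionic 1,3-shift of a prenyl group at low temperature; it sets out from 17 and comes back at 21. The allyl ether of 17 is cleaved (Pd(PPh3)4 cat., morpholine, THF, rt) to 3-[3,4-bis(methoxymethoxy)-5-(3-methylbut-2-en-1-yl)phenyl]-5-hydroxy-7-(methoxymethoxy)-4H-chromen-4-one F11. O-Prenylation of the chelated hydroxyl (prenyl bromide 12, K2CO3, DMF, 60 °C) gives 3-[3,4-bis(methoxymethoxy)-5-(3-methylbut-2-en-1-yl)phenyl]-7-(methoxymethoxy)-5-[(3-methylbut-2-en-1-yl)oxy]-4H-chromen-4-one F12. Montmorillonite K10 in CH2Cl2 at 0 °C should then move the prenyl group from O5 to the ortho carbon C6 through a tight ion pair held at the C4=O/O5 chelate, which gives 21 directly and makes step 9 unnecessary; any C8 isomer would have to be separated.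

**Further compounds**

F1 | step 11 | 2-(methoxymethoxy)phenol | COCOc1ccccc1O
F2 | step 11 | 4-bromo-2-(methoxymethoxy)phenol | COCOc1cc(Br)ccc1O
F3 | step 11 | 4-bromo-2-(methoxymethoxy)-1-[(2-methylbut-3-yn-2-yl)oxy]benzene | C#CC(C)(C)Oc1ccc(Br)cc1OCOC
F4 | step 11 | 6-bromo-8-(methoxymethoxy)-2,2-dimethyl-2H-chromene | COCOc1cc(Br)cc2C=CC(C)(C)Oc12
F5 | step 11 | 2-[8-(methoxymethoxy)-2,2-dimethyl-2H-chromen-6-yl]-4,4,5,5-tetramethyl-1,3,2-dioxaborolane | COCOc1cc(B2OC(C)(C)C(C)(C)O2)cc2C=CC(C)(C)Oc12
F6 | step 11 | 5-(allyloxy)-7-(methoxymethoxy)-3-[8-(methoxymethoxy)-2,2-dimethyl-2H-chromen-6-yl]-4H-chromen-4-one | O=c1c(-c2cc(OCOC)c3OC(C)(C)C=Cc3c2)coc2cc(OCOC)cc(OCC=C)c12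
F7 | step 11 | 6-allyl-5-hydroxy-7-(methoxymethoxy)-3-[8-(methoxymethoxy)-2,2-dimethyl-2H-chromen-6-yl]-4H-chromen-4-one | O=c1c(-c2cc(OCOC)c3OC(C)(C)C=Cc3c2)coc2cc(OCOC)c(CC=C)c(O)c12
F8 | step 11 | 5-hydroxy-7-(methoxymethoxy)-3-[8-(methoxymethoxy)-2,2-dimethyl-2H-chromen-6-yl]-6-(3-methylbut-2-en-1-yl)-4H-chromen-4-one | O=c1c(-c2cc(OCOC)c3OC(C)(C)C=Cc3c2)coc2cc(OCOC)c(CC=C(C)C)c(O)c12
F9 | step 6 | 4-bromo-2-(methoxymethoxy)-6-(3-methylbut-2-en-1-yl)phenol | COCOc1cc(Br)cc(CC=C(C)C)c1O
F10 | step 6 | 5-bromo-1,2-bis(methoxymethoxy)-3-(3-methylbut-2-en-1-yl)benzene | COCOc1cc(Br)cc(CC=C(C)C)c1OCOC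
F11 | step 8 | 3-[3,4-bis(methoxymethoxy)-5-(3-methylbut-2-en-1-yl)phenyl]-5-hydroxy-7-(methoxymethoxy)-4H-chromen-4-one | O=c1c(-c2cc(CC=C(C)C)c(OCOC)c(OCOC)c2)coc2cc(OCOC)cc(O)c12
F12 | step 8 | 3-[3,4-bis(methoxymethoxy)-5-(3-methylbut-2-en-1-yl)phenyl]-7-(methoxymethoxy)-5-[(3-methylbut-2-en-1-yl)oxy]-4H-chromen-4-one | O=c1c(-c2cc(CC=C(C)C)c(OCOC)c(OCOC)c2)coc2cc(OCOC)cc(OCC=C(C)C)c12
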